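**Retros­ynthetic overview**

1. Eudesmane numbering is used: ring A = C1–C5, C10; ring B = C5–C10; C11 on C7, C14 on C10, C15 on C4. The ester is made last from triol 17 and epoxy acid 20, and the 3α,4α-diol comes from the C3=C4 olefin of dienone 16.
2. The C8 ketone and the C14 methyl are traced back to one temporary ring, the bridged 14,8β-lactone 12 (C14 at the carboxyl level).
3. Key disconnection: retro-Diels–Alder of ring A (bonds C1–C2 and C5–C10) to the monocyclic α-methylene-γ-butyrolactone 11. Rings A and B form together, after the lactone ring is made and before it is removed.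
4. Enabling feature: ring A holds a vicinal cis-diol at C3/C4 (a masked C3=C4, the cyclohexene retron) beside two plain CH2 groups, C1 and C2. In ring B, C14 on C10 and the oxygen on C8 are 1,3-related across C9, so at the C8 alcohol level they can be tied as a lactone O8–C14(=O) that activates C1=C10 as dienophile and passes the C8 configuration on to C10 and C5.
5. 11 is assembled from 2-methylbut-3-yn-2-ol (silylformylation, asymmetric 2-(ethoxycarbonyl)allylation) and (E)-1-iodo-2-methylbuta-1,3-diene (Hiyama–Denmark coupling).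

Key step: step 7

Remark: the sense of induction in step 2 is assumed to be the one that gives the (5R) lactone with the (R)-SEGPHOS-modified iridium catalyst; should it be opposite, the (S) ligand is used.

**Route**

Step 1
Reactants: 1 2-methylbut-3-yn-2-ol
Product: 2 (2Z)-3-[benzyl(dimethyl)silyl]-2-(2-hydroxypropan-2-yl)prop-2-enal
Conditions: BnMe2SiH (1.1 equiv), CO (20 atm), Rh4(CO)12 (0.5 mol %), Et3N (0.5 equiv), toluene, 60 °C
Reagents that add atoms: benzyl(dimethyl)silane C[SiH](C)Cc1ccccc1; carbon monoxide [C-]#[O+]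
Why: Rhodium-catalysed silylformylation adds silicon and formyl syn across the terminal alkyne with silicon on the terminal carbon, so the silyl group should end up cis to the new aldehyde (the later C8) while the tertiary hydroxyl stays free under amine buffering.

Step 2
Reactants: 2 (2Z)-3-[benzyl(dimethyl)silyl]-2-(2-hydroxypropan-2-yl)prop-2-enal
Product: 4 (5R)-5-{(1E)-1-[benzyl(dimethyl)silyl]-3-hydroxy-3-methylbut-1-en-2-yl}-3-methylideneoxolan-2-one, via hydroxy ester 3 (not isolated)
Conditions: ethyl 2-{[(tert-butoxycarbonyl)oxy]methyl}prop-2-enoate (2 equiv), [Ir(cod)Cl]2 (2.5 mol %), (R)-SEGPHOS (5 mol %), 4-cyano-3-nitrobenzoic acid (10 mol %), Cs2CO3 (20 mol %), i-PrOH (2 equiv), THF, 60 °C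
Reagents that add atoms: ethyl 2-{[(tert-butoxycarbonyl)oxy]methyl}prop-2-enoate CCOC(=O)C(=C)COC(=O)OC(C)(C)C
Why: Iridium-catalysed transfer-hydrogenative 2-(alkoxycarbonyl)allylation from the aldehyde oxidation level should add the allyl unit to one aldehyde face under catalyst control (C8 set as R), and the γ-hydroxy ester then closes to the α-methylene-γ-butyrolactone.

Step 3
Reactants: 5 prop-2-yn-1-ol
Product: 7 (2E)-3-iodo-2-methylprop-2-en-1-ol, via alkenylalane 6 (not isolated)
Conditions: Me3Al (3 equiv), Cp2ZrCl2 (0.25 equiv), CH2Cl2, 0 → 23 °C; then [I][I] (1.2 equiv), THF, −30 → 0 °C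
Reagents that add atoms: trimethylaluminium C[Al](C)C; iodine [I][I]
Why: Negishi zirconium-catalysed carboalumination adds methyl and aluminium syn (methyl to the inner carbon), and iodinolysis with retention should give the E iodide only.

Step 4
Reactants: 7 (2E)-3-iodo-2-methylprop-2-en-1-ol
Product: 8 (2E)-3-iodo-2-methylprop-2-enal
Conditions: MnO2 (15 equiv), CH2Cl2, 23 °C
Reagents that add atoms: none
Why: Allylic oxidation with MnO2 is neutral and should leave the alkenyl iodide and its geometry untouched.

Step 5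
Reactants: 8 (2E)-3-iodo-2-methylprop-2-enal
Product: 9 (1E)-1-iodo-2-methylbuta-1,3-diene
Conditions: Ph3PCH3Br (1.3 equiv), n-BuLi (1.25 equiv), THF, 0 °C; then 8, −78 → 0 °C; product kept as a cold pentane solution
Reagents that add atoms: methyltriphenylphosphonium bromide C[P+](c1ccccc1)(c1ccccc1)c1ccccc1.[Br-]
Why: Wittig methylenation of the enal should give the volatile diene without touching the trisubstituted iodoalkene.

Step 6
Reactants: 4 (5R)-5-{(1E)-1-[benzyl(dimethyl)silyl]-3-hydroxy-3-methylbut-1-en-2-yl}-3-methylideneoxolan-2-one; 9 (1E)-1-iodo-2-methylbuta-1,3-diene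
Product: 11 (5R)-5-[(3E,5E)-2-hydroxy-2,6-dimethylocta-3,5,7-trien-3-yl]-3-methylideneoxolan-2-one, via silanol 10 (not isolated)
Conditions: TBAF (2.2 equiv), THF, 0 °C, 15 min; then 9 (1.3 equiv), Pd2(dba)3·CHCl3 (2.5 mol %), 23 °C
Reagents that add atoms: none
Why: Hiyama–Denmark coupling in its benzyldimethylsilyl form: fluoride removes the benzyl group, the silanolate transmetalates to the dienylpalladium iodide, and both alkene geometries are retained, so C5 stays cis to C8 and C6 trans to C3; the phosphine-free catalyst should not ionise the allylic lactone C–O bond.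

Step 7
Reactants: 11 (5R)-5-[(3E,5E)-2-hydroxy-2,6-dimethylocta-3,5,7-trien-3-yl]-3-methylideneoxolan-2-one
Product: 12 11-hydroxy-5α-eudesma-3,6-dien-14,8β-olide (trans-fused; C14 is β on C10 and lactonised to the 8β-oxygen)
Conditions: toluene (0.005 M), BHT (0.2 equiv), 130 °C, sealed tube, 24 h
Reagents that add atoms: none
Why: A thermal, concerted but asynchronous [4+2] cycloaddition (type 1 intramolecular Diels–Alder) joins the diene C2=C3–C4(CH3)=C5 to the ester-activated exocyclic alkene C1=C10 of the α-methylene lactone, forming C1–C2 and C5–C10 and leaving C3=C4 where the diol is needed. The closest known reaction types are intramolecular Diels–Alder reactions of 1,7,9-decatrienes with an alkoxycarbonyl group on the inner dienophile carbon and intermolecular Diels–Alder reactions of α-methylene-γ-butyrolactones. Ring A is the new cyclohexene of the cycloaddition (closed by C1–C2, both dienophile carbons inside the ring), and ring B closes at the same time through C5–C10 as a six-membered ring over the four-atom tether C6=C7–C8–C9, so the lactone becomes the two-atom bridge of a 6-oxabicyclo[3.2.1]octenone. C10 is controlled by C8, because the diene can reach C10 only on the lactone face that carries C7, so C14 and O8 end up cis (10β-C14 from the 8R centre); C5 is controlled by the endo mode, in which the diene lies over the lactone carbonyl and C4 takes the equatorial position of the developing ring B chair, putting H5 anti to C14 (trans ring fusion). The step needs intramolecular over intermolecular reaction (high dilution, BHT against radical oligomerisation), endo over exo (exo would push C4 axial, syn to the C9 methylene), and a diene that survives heating: the E C4=C5 bond keeps C6 on the outer diene position and rules out 6π closure of the triene, and the inside substituents C15 and C8 disfavour the s-cis C4=C5–C6=C7 geometry that a 1,5-hydrogen shift would need.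

Step 8
Reactants: 12 11-hydroxy-5α-eudesma-3,6-dien-14,8β-olide
Product: 13 8β,14-epoxy-5α-eudesma-3,6-diene-11,14-diol (lactol; both C14 epimers)
Conditions: i-Bu2AlH (2.5 equiv), CH2Cl2, −78 °C; aqueous Rochelle salt
Reagents that add atoms: none
Why: Half-reduction of the only carbonyl group; the bridged aluminium hemiacetal should be stable at −78 °C and gives the lactol on work-up.

Step 9
Reactants: 13 8β,14-epoxy-5α-eudesma-3,6-diene-11,14-diol
Product: 15 5α-eudesma-3,6-diene-8β,11-diol (10β-methyl), via tosylhydrazone 14 (not isolated)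
Conditions: TsNHNH2 (1.3 equiv), EtOH, 50 °C; then catecholborane (4 equiv), CHCl3, 0 °C; then NaOAc·3H2O, 60 °C
Reagents that add atoms: none
Why: Caglioti-type reduction: the open hydroxy aldehyde form is trapped as its tosylhydrazone, hydride reduction and loss of sulfinate and N2 should turn the neopentyl CH=N into the C14 methyl under near-neutral conditions that spare both allylic alcohols; C10 is quaternary and cannot epimerise.

Step 10
Reactants: 15 5α-eudesma-3,6-diene-8β,11-diol
Product: 16 11-hydroxy-5α-eudesma-3,6-dien-8-one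
Conditions: Dess–Martin periodinane (1.3 equiv), NaHCO3 (3 equiv), CH2Cl2, 0 → 23 °C
Reagents that add atoms: none
Why: Buffered Dess–Martin oxidation should oxidise the only secondary alcohol to the enone while the tertiary C11 hydroxyl and the doubly allylic H5 stay untouched.

Step 11
Reactants: 16 11-hydroxy-5α-eudesma-3,6-dien-8-one
Product: 17 3α,4α,11-trihydroxy-5α-eudesm-6-en-8-one
Conditions: OsO4 (2 mol %), NMO (1.3 equiv), acetone–H2O (8:1), 0 → 23 °C
Reagents that add atoms: N-methylmorpholine N-oxide C[N+]1([O-])CCOCC1; water O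
Why: Upjohn dihydroxylation should pick the isolated, electron-rich C3=C4 bond over the hindered enone C6=C7 and attack from the α face, anti to the axial 10β-methyl, giving the 3α,4α-cis-diol (C3 axial O, C4 equatorial OH, C15 β).

Step 12
Reactants: 18 (2E)-2-methylbut-2-en-1-ol
Product: 19 [(2R,3R)-2,3-dimethyloxiran-2-yl]methanol
Conditions: Ti(OiPr)4 (10 mol %), D-(−)-diethyl tartrate (12 mol %), t-BuOOH (2 equiv), 4 Å MS, CH2Cl2, −20 °C
Reagents that add atoms: tert-butyl hydroperoxide CC(C)(C)OO
Why: Katsuki–Sharpless epoxidation; the D-(−)-tartrate delivers oxygen to the face that gives the (2R,3R) epoxide, and the E geometry fixes CH2OH trans to the C3 methyl.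

Step 13
Reactants: 19 [(2R,3R)-2,3-dimethyloxiran-2-yl]methanol
Product: 20 (2S,3R)-2,3-dimethyloxirane-2-carboxylic acid
Conditions: RuCl3·xH2O (2 mol %), NaIO4 (4 equiv), CCl4–MeCN–H2O (2:2:3), 23 °C
Reagents that add atoms: sodium periodate [Na+].[O-]I(=O)(=O)=O; water O
Why: Ruthenium tetroxide generated in situ oxidises the primary alcohol to the acid without opening the epoxide; C2 has no hydrogen, so nothing epimerises (the descriptor at C2 changes from R to S only through the priority rules).

Step 14
Reactants: 17 3α,4α,11-trihydroxy-5α-eudesm-6-en-8-one; 20 (2S,3R)-2,3-dimethyloxirane-2-carboxylic acid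
Product: 22 3α-{[(2S,3R)-2,3-dimethyloxiran-2-yl]carbonyloxy}-4α,11-dihydroxy-5α-eudesm-6-en-8-one (CNP0272928.1), via mixed anhydride 21 (not isolated)
Conditions: 20 (2 equiv), 2,4,6-trichlorobenzoyl chloride (2 equiv), Et3N (3 equiv), THF, 23 °C; then 17, DMAP (3 equiv), toluene, 23 → 50 °C
Reagents that add atoms: none
Why: Yamaguchi esterification should acylate the only secondary hydroxyl (3α) and leave the two tertiary alcohols, the enone and the epoxide unchanged.

**Compound list**

1 | 2-methylbut-3-yn-2-ol | CC(C)(O)C#C | starting material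
2 | (2Z)-3-[benzyl(dimethyl)silyl]-2-(2-hydroxypropan-2-yl)prop-2-enal | O=C/C(=C\[Si](C)(C)Cc1ccccc1)C(C)(C)O | intermediate
3 | ethyl (4R,5E)-6-[benzyl(dimethyl)silyl]-4-hydroxy-5-(2-hydroxypropan-2-yl)-2-methylidenehex-5-enoate | CCOC(=O)C(=C)C[C@@H](O)/C(=C\[Si](C)(C)Cc1ccccc1)C(C)(C)O | intermediate
4 | (5R)-5-{(1E)-1-[benzyl(dimethyl)silyl]-3-hydroxy-3-methylbut-1-en-2-yl}-3-methylideneoxolan-2-one | O=C1O[C@H](CC1=C)/C(=C\[Si](C)(C)Cc1ccccc1)C(C)(C)O | intermediate
5 | prop-2-yn-1-ol | C#CCO | starting material
6 | dimethyl{[(2E)-3-(dimethylalumanyl)-2-methylprop-2-en-1-yl]oxy}alumane | C[Al](C)/C=C(\C)CO[Al](C)C | intermediate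
7 | (2E)-3-iodo-2-methylprop-2-en-1-ol | OC/C(C)=C/I | intermediate
8 | (2E)-3-iodo-2-methylprop-2-enal | O=C/C(C)=C/I | intermediate
9 | (1E)-1-iodo-2-methylbuta-1,3-diene | C=C/C(C)=C/I | intermediate
10 | (5R)-5-{(1E)-3-hydroxy-1-[hydroxy(dimethyl)silyl]-3-methylbut-1-en-2-yl}-3-methylideneoxolan-2-one | O=C1O[C@H](CC1=C)/C(=C\[Si](C)(C)O)C(C)(C)O | intermediate
11 | (5R)-5-[(3E,5E)-2-hydroxy-2,6-dimethylocta-3,5,7-trien-3-yl]-3-methylideneoxolan-2-one (C5 cis to C8 across C6=C7) | O=C1O[C@H](CC1=C)/C(=C\C=C(/C)C=C)C(C)(C)O | intermediate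
12 | 11-hydroxy-5α-eudesma-3,6-dien-14,8β-olide | CC1=CCC[C@@]23C[C@@H](OC2=O)C(C(C)(C)O)=C[C@@H]13 | intermediate
13 | 8β,14-epoxy-5α-eudesma-3,6-diene-11,14-diol (lactol) | CC1=CCC[C@@]23C[C@@H](OC2O)C(C(C)(C)O)=C[C@@H]13 | intermediate
14 | 8β,11-dihydroxy-5α-eudesma-3,6-dien-14-al 4-methylbenzenesulfonylhydrazone | CC1=CCC[C@]2(C=NNS(=O)(=O)c3ccc(C)cc3)C[C@@H](O)C(C(C)(C)O)=C[C@@H]12 | intermediate
15 | 5α-eudesma-3,6-diene-8β,11-diol | CC1=CCC[C@]2(C)C[C@@H](O)C(C(C)(C)O)=C[C@@H]12 | intermediate
16 | 11-hydroxy-5α-eudesma-3,6-dien-8-one | CC1=CCC[C@]2(C)CC(=O)C(C(C)(C)O)=C[C@@H]12 | intermediate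
17 | 3α,4α,11-trihydroxy-5α-eudesm-6-en-8-one | O[C@@H]1CC[C@]2(C)CC(=O)C(C(C)(C)O)=C[C@H]2[C@]1(C)O | intermediate
18 | (2E)-2-methylbut-2-en-1-ol | C/C=C(\C)CO | starting material
19 | [(2R,3R)-2,3-dimethyloxiran-2-yl]methanol | C[C@H]1O[C@]1(C)CO | intermediate
20 | (2S,3R)-2,3-dimethyloxirane-2-carboxylic acid | C[C@H]1O[C@]1(C)C(=O)O | intermediate
21 | (2S,3R)-2,3-dimethyloxirane-2-carboxylic 2,4,6-trichlorobenzoic anhydride | C[C@H]1O[C@]1(C)C(=O)OC(=O)c1c(Cl)cc(Cl)cc1Cl | intermediate
22 | 3α-{[(2S,3R)-2,3-dimethyloxiran-2-yl]carbonyloxy}-4α,11-dihydroxy-5α-eudesm-6-en-8-one | C[C@H]1O[C@]1(C)C(=O)O[C@@H]1CC[C@]2(C)CC(=O)C(C(C)(C)O)=C[C@H]2[C@]1(C)O | target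

**Count and risks**

Total step count: 14. Longest linear sequence: 10 steps (5 → 7 → 8 → 9 → 11 → 12 → 13 → 15 → 16 → 17 → 22; steps 3–11 and 14).

Steps most likely to fail:

Step 7. The cycloaddition has to pass through a bridged transition state. If ring strain slows it, intermolecular Diels–Alder dimerisation and radical oligomerisation of the α-methylene lactone take over, and the endo preference that gives the trans ring fusion may erode. The fallback gives up the lactone and uses an unstrained, unactivated all-carbon tether; it sets out from 2. Iridium-catalysed transfer-hydrogenative methallylation of 2 (methallyl chloride, catalyst system of step 2 with the other ligand antipode) should give (4S,5E)-6-[benzyl(dimethyl)silyl]-5-(2-hydroxypropan-2-yl)-2-methylhexa-1,5-dien-4-ol F1. Hiyama–Denmark coupling with 9 as in step 6, through (4S,5E)-6-[hydroxy(dimethyl)silyl]-5-(2-hydroxypropan-2-yl)-2-methylhexa-1,5-dien-4-ol F2, should give (4S,5E,7E)-5-(2-hydroxypropan-2-yl)-2,8-dimethyldeca-1,5,7,9-tetraen-4-ol F3. Phenylboronic acid (toluene, 4 Å MS, 23 °C) ties O8 and O11 into the 2-phenyl-1,3,2-dioxaborinane of the tetraene diol F4. This is heated (toluene, 0.005 M, BHT, 170 °C) for a thermal type 1 intramolecular Diels–Alder reaction to the phenylboronate of 5α-eudesma-3,6-diene-8α,11-diol F5. Here the boronate ring holds the C8–O bond near the plane of C6=C7, so the 8S centre should leave one diene face open. H2O2 with aqueous NaHCO3 in THF at 0 °C frees 5α-eudesma-3,6-diene-8α,11-diol F6, the C8 epimer of 15, and Dess–Martin oxidation as in step 10 comes back to the route at 16.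

Step 2. Transfer hydrogenation of the hindered, α-branched enal (reduction of the aldehyde or of the conjugated double bond) may outrun C–C coupling, or the facial discrimination may be low. The fallback sets out from 2. Brønsted acid-catalysed enantioselective propargylation with allenylboronic acid pinacol ester (TRIP-type chiral phosphoric acid, the antipode that gives the 4R alcohol, toluene, 4 Å MS, 0 °C) should give (4R,5E)-6-[benzyl(dimethyl)silyl]-5-(2-hydroxypropan-2-yl)hex-5-en-1-yn-4-ol F7. Palladium-catalysed cyclocarbonylation (PdCl2, SnCl2, PPh3, CO at 7 atm, MeCN, 75 °C) then closes the α-methylene lactone and comes back to the route at 4.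

Step 6. Fluoride or adventitious hydroxide may add to the α-methylene lactone or isomerise it, or protodesilylation may outrun transmetalation. The fallback sets out from 4. Iododesilylation (N-iodosuccinimide, hexafluoroisopropanol, 0 °C, retention) should give (5R)-5-[(1E)-3-hydroxy-1-iodo-3-methylbut-1-en-2-yl]-3-methylideneoxolan-2-one F8. Negishi coupling with [(1E)-2-methylbuta-1,3-dien-1-yl]zinc bromide F9 (from 9: t-BuLi, Et2O, −78 °C; then ZnBr2) under Pd2(dba)3 and tri(2-furyl)phosphine in THF at 23 °C forms the same C5–C6 bond without fluoride and comes back to the route at 11.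

**Further compounds**

F1 | step 7 | (4S,5E)-6-[benzyl(dimethyl)silyl]-5-(2-hydroxypropan-2-yl)-2-methylhexa-1,5-dien-4-ol | C=C(C)C[C@H](O)/C(=C\[Si](C)(C)Cc1ccccc1)C(C)(C)O
F2 | step 7 | (4S,5E)-6-[hydroxy(dimethyl)silyl]-5-(2-hydroxypropan-2-yl)-2-methylhexa-1,5-dien-4-ol | C=C(C)C[C@H](O)/C(=C\[Si](C)(C)O)C(C)(C)O
F3 | step 7 | (4S,5E,7E)-5-(2-hydroxypropan-2-yl)-2,8-dimethyldeca-1,5,7,9-tetraen-4-ol | C=C(C)C[C@H](O)/C(=C\C=C(/C)C=C)C(C)(C)O
F4 | step 7 | 2-phenyl-1,3,2-dioxaborinane of the tetraene diol | C=C(C)C[C@@H]1OB(c2ccccc2)OC(C)(C)/C1=C/C=C(\C)C=C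
F5 | step 7 | phenylboronate of 5α-eudesma-3,6-diene-8α,11-diol | CC1=CCC[C@]2(C)C[C@@H]3OB(c4ccccc4)OC(C)(C)C3=C[C@@H]12
F6 | step 7 | 5α-eudesma-3,6-diene-8α,11-diol | CC1=CCC[C@]2(C)C[C@H](O)C(C(C)(C)O)=C[C@@H]12
F7 | step 2 | (4R,5E)-6-[benzyl(dimethyl)silyl]-5-(2-hydroxypropan-2-yl)hex-5-en-1-yn-4-ol | C#CC[C@@H](O)/C(=C\[Si](C)(C)Cc1ccccc1)C(C)(C)O
F8 | step 6 | (5R)-5-[(1E)-3-hydroxy-1-iodo-3-methylbut-1-en-2-yl]-3-methylideneoxolan-2-one | O=C1O[C@H](CC1=C)/C(=C\I)C(C)(C)O
F9 | step 6 | [(1E)-2-methylbuta-1,3-dien-1-yl]zinc bromide | C=C/C(C)=C/[Zn]Br
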